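The 28-membered lactone (C1 = lactone carbonyl, C27 = carbinol carbon on the ring oxygen) is opened at C10–C11, the CH2–CH(OH) bond inside the C9/C11/C13 triol. One BF3-mediated intramolecular Mukaiyama aldol joins a C9 silyl enol ether to the C11 aldehyde: it closes the macrocycle and sets C11, exploiting the β-silyloxy stereocentre C13 for 1,3-anti induction, and leaves a C9 ketone that the new C11 hydroxyl then directs to the syn C9 carbinol. The precursor is an open-chain pentaenyl ester with enol silane and aldehyde termini, assembled by Stille union of a C1–C10/C24–C27 vinyl iodide with a C11–C23 tetraenyl stannane.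

Key step: step 21

Remark: locants C1–C27 are those defined above; glutaconaldehyde potassium salt, (2R,3R)-2,3-dimethyloxirane and (E)-1,2-bis(tributylstannyl)ethene are taken as purchasable.

Step 1
Reactants: 1 1-methylcyclopentene
Product: 3 5-oxohexanal, via secondary ozonide 2 (not isolated)
Conditions: O3, CH2Cl2, −78 °C; then PPh3, −78 °C to rt
Reagents that add atoms: ozone, [O-][O+]=O
Why: Ozonolysis with reductive work-up should open the ring alkene to the keto aldehyde that carries C5–C10 with the C9 methyl ketone already in place.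

Step 2
Reactants: 3 5-oxohexanal; 4 allyltributylstannane
Product: 5 (S)-6-hydroxynon-8-en-2-one
Conditions: (R)-BINOL (10 mol%), Ti(OiPr)4 (10 mol%), 4 Å molecular sieves, CH2Cl2, −20 °C; aq NaHCO3
Reagents that add atoms: none
Why: Keck asymmetric allylation should deliver the allyl group to the Re face of the aldehyde under control of the (R)-BINOL titanium catalyst, leaving the less electrophilic methyl ketone alone and setting C5.

Step 3
Reactants: 5 (S)-6-hydroxynon-8-en-2-one
Product: 6 (S)-6-[(tert-butyldimethylsilyl)oxy]non-8-en-2-one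
Conditions: TBSCl, imidazole, DMF, rt
Reagents that add atoms: tert-butyldimethylsilyl chloride, CC(C)(C)[Si](C)(C)Cl
Why: Standard silylation should protect the C5 hydroxyl as a fluoride-labile ether under conditions too mild to enolise the ketone.

Step 4
Reactants: 6 (S)-6-[(tert-butyldimethylsilyl)oxy]non-8-en-2-one
Product: 8 (S)-3-[(tert-butyldimethylsilyl)oxy]-7-oxooctanal, via 1,2,4-trioxolane 7 (not isolated)
Conditions: O3, CH2Cl2, −78 °C; then PPh3, −78 °C to rt
Reagents that add atoms: ozone, [O-][O+]=O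
Why: Ozonolysis of the terminal alkene should unmask the C3 aldehyde while ketone and silyl ether stay untouched.

Step 5
Reactants: 8 (S)-3-[(tert-butyldimethylsilyl)oxy]-7-oxooctanal; 9 (S)-4-benzyl-3-propionyloxazolidin-2-one
Product: 11 (S)-4-benzyl-3-[(2S,3R,5S)-5-[(tert-butyldimethylsilyl)oxy]-3-hydroxy-2-methyl-9-oxodecanoyl]oxazolidin-2-one, via dibutylboron Z-enolate 10 (not isolated)
Conditions: 9, Bu2BOTf, i-Pr2NEt, CH2Cl2, 0 °C; then 8, −78 to 0 °C; pH 7 buffer, MeOH, H2O2
Reagents that add atoms: none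
Why: In the Evans syn aldol the Z-boron enolate adds to the aldehyde (much faster than to the ketone) through a closed chair transition state, the auxiliary setting C2 (S) and C3 (R) syn regardless of the C5 centre.

Step 6
Reactants: 11 the aldol adduct
Product: 12 (S)-4-benzyl-3-[(2S,3R,5S)-3,5-bis[(tert-butyldimethylsilyl)oxy]-2-methyl-9-oxodecanoyl]oxazolidin-2-one
Conditions: TBSOTf, 2,6-lutidine, CH2Cl2, −78 °C
Reagents that add atoms: tert-butyldimethylsilyl triflate, CC(C)(C)[Si](C)(C)OS(=O)(=O)C(F)(F)F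
Why: Silyl triflate with a hindered pyridine base should silylate the C3 hydroxyl at low temperature without forming an enol silane from the ketone and blocks retro-aldol in the next step.

Step 7
Reactants: 12 the bis-silyl imide
Product: 14 (2S,3R,5S)-3,5-bis[(tert-butyldimethylsilyl)oxy]-2-methyl-9-oxodecanoic acid, via lithium peroxycarboxylate 13 (not isolated)
Conditions: LiOH, H2O2, THF/H2O, 0 °C; then Na2SO3; HCl to pH 3
Reagents that add atoms: hydrogen peroxide, OO
Why: Lithium hydroperoxide should attack the exocyclic imide carbonyl selectively and release the acid without epimerising C2.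

Step 8
Reactants: 15 (2R,3R)-2,3-dimethyloxirane; 16 lithium acetylide–ethylenediamine complex
Product: 17 (2R,3R)-3-methylpent-4-yn-2-ol
Conditions: DMSO, rt; H2O work-up
Reagents that add atoms: none
Why: SN2 opening of the C2-symmetric trans-epoxide by acetylide with inversion at the attacked carbon should give the C26 methyl/C27 hydroxyl pair as a single stereoisomer in one step.

Step 9
Reactants: 17 (2R,3R)-3-methylpent-4-yn-2-ol
Product: 19 (2R,3R,4E)-5-iodo-3-methylpent-4-en-2-ol, via bis-zirconocene alkenyl alkoxide 18 (not isolated)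
Conditions: Cp2Zr(H)Cl (2.2 equiv), THF, rt; then I2, 0 °C
Reagents that add atoms: iodine, [I][I]
Why: Hydrozirconation of the terminal alkyne is a syn addition with zirconium at the terminus (one equivalent is consumed by the hydroxyl), and iodinolysis with retention should give the E vinyl iodide (C24=C25).

Step 10
Reactants: 14 the C1–C10 acid; 19 (2R,3R,4E)-5-iodo-3-methylpent-4-en-2-ol
Product: 21 (2R,3R,4E)-5-iodo-3-methylpent-4-en-2-yl (2S,3R,5S)-3,5-bis[(tert-butyldimethylsilyl)oxy]-2-methyl-9-oxodecanoate, via mixed anhydride 20 (not isolated)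
Conditions: 2,4,6-trichlorobenzoyl chloride, Et3N, toluene, rt; then 19, DMAP, rt
Reagents that add atoms: none
Why: Yamaguchi esterification through the mixed aroyl anhydride should acylate the hindered C27 alcohol under DMAP catalysis and so install the future lactone linkage early, without epimerising C2.

Step 11
Reactants: 21 the keto ester
Product: 23 (2R,3R,4E)-5-iodo-3-methylpent-4-en-2-yl (2S,3R,5S)-3,5,9-tris[(tert-butyldimethylsilyl)oxy]-2-methyldec-9-enoate, via lithium enolate 22 (not isolated)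
Conditions: LiN(SiMe3)2 (1.1 equiv), THF, −78 °C; then TBSCl, DMPU, −78 to −30 °C; work-up with Et3N-treated silica
Reagents that add atoms: tert-butyldimethylsilyl chloride, CC(C)(C)[Si](C)(C)Cl
Why: Kinetic deprotonation at the unhindered C10 methyl group (faster than at C8 or at the hindered ester α-CH) followed by O-silylation should fix the terminal enol silane needed for the ring closure.

Step 12
Reactants: 24 glutaconaldehyde potassium salt
Product: 25 (2E,4E)-5-bromopenta-2,4-dienal
Conditions: PPh3, Br2, CH2Cl2, 0 °C; then 24, 0 °C to rt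
Reagents that add atoms: bromine, BrBr
Why: Dibromotriphenylphosphorane should convert the enolate oxygen into a vinyl bromide by addition–elimination, giving the E,E bromodienal that supplies C17–C21.

Step 13
Reactants: 25 (2E,4E)-5-bromopenta-2,4-dienal; 26 (triphenylphosphoranylidene)acetaldehyde
Product: 27 (2E,4E,6E)-7-bromohepta-2,4,6-trienal
Conditions: toluene, 60 °C
Reagents that add atoms: none
Why: Wittig reaction with the stabilised formyl ylide should be E-selective and extend the dienal by C15–C16, one equivalent of ylide limiting further homologation.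

Step 14
Reactants: 27 (2E,4E,6E)-7-bromohepta-2,4,6-trienal; 28 (S)-4-benzyl-3-propionylthiazolidine-2-thione
Product: 30 (S)-4-benzyl-3-[(2S,3R,4E,6E,8E)-9-bromo-3-hydroxy-2-methylnona-4,6,8-trienoyl]thiazolidine-2-thione, via chlorotitanium Z-enolate 29 (not isolated)
Conditions: 28, TiCl4, i-Pr2NEt, N-methylpyrrolidinone, CH2Cl2, 0 °C; then 27, −78 to 0 °C; aqueous work-up
Reagents that add atoms: none
Why: In the Crimmins titanium aldol with amine and N-methylpyrrolidinone the Z-enolate reacts through a non-chelated chair transition state to give the Evans-syn adduct, the auxiliary setting C14 and C15 by 1,2-addition to the trienal.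

Step 15
Reactants: 30 the trienyl aldol adduct; 31 ethyl potassium malonate
Product: 33 ethyl (4S,5R,6E,8E,10E)-11-bromo-5-hydroxy-4-methyl-3-oxoundeca-6,8,10-trienoate, via acylmalonic half-ester 32 (not isolated)
Conditions: MgCl2, imidazole, THF, rt; aq HCl work-up
Reagents that add atoms: none
Why: In this Masamune-type decarboxylative Claisen condensation the magnesium malonate displaces the activated thiazolidinethione amide and loses CO2, adding C11–C12 and leaving the free C15 hydroxyl needed to direct the next step.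

Step 16
Reactants: 33 the δ-hydroxy β-keto ester
Product: 34 ethyl (3R,4R,5R,6E,8E,10E)-11-bromo-3,5-dihydroxy-4-methylundeca-6,8,10-trienoate
Conditions: Me4NBH(OAc)3, MeCN/AcOH (1:1), −30 °C
Reagents that add atoms: none
Why: In the Evans–Saksena reduction the C15 hydroxyl binds the acetoxyborohydride and delivers hydride intramolecularly through a chair transition state, which should give the 13,15-anti diol and set C13.

Step 17
Reactants: 34 the anti diol
Product: 35 ethyl (3R,4R,5R,6E,8E,10E)-11-bromo-3,5-bis[(tert-butyldimethylsilyl)oxy]-4-methylundeca-6,8,10-trienoate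
Conditions: TBSOTf (2.5 equiv), 2,6-lutidine, CH2Cl2, −78 to 0 °C
Reagents that add atoms: tert-butyldimethylsilyl triflate, CC(C)(C)[Si](C)(C)OS(=O)(=O)C(F)(F)F
Why: Double silylation should protect both hindered secondary hydroxyls as fluoride-labile ethers and prevent lactonisation of the dihydroxy ester.

Step 18
Reactants: 35 the bis-silyl ester
Product: 37 (3R,4R,5R,6E,8E,10E)-11-bromo-3,5-bis[(tert-butyldimethylsilyl)oxy]-4-methylundeca-6,8,10-trienal, via aluminium hemiacetal 36 (not isolated)
Conditions: i-Bu2AlH (1.05 equiv), CH2Cl2, −78 °C; then MeOH and aqueous work-up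
Reagents that add atoms: none
Why: The tetrahedral aluminium hemiacetal is stable at −78 °C, so partial reduction of the ester should stop at the C11 aldehyde, with the trienyl bromide inert.

Step 19
Reactants: 37 the bromotrienyl aldehyde; 38 (E)-1,2-bis(tributylstannyl)ethene
Product: 39 (3R,4R,5R,6E,8E,10E,12E)-3,5-bis[(tert-butyldimethylsilyl)oxy]-4-methyl-13-(tributylstannyl)trideca-6,8,10,12-tetraenal
Conditions: 38 (3 equiv), PdCl2(MeCN)2 (5 mol%), DMF, rt, dark
Reagents that add atoms: none
Why: Stille coupling proceeds with retention at both alkenes and tolerates the aldehyde, and the excess of the bis-stannane should limit reaction to one tin, adding C22–C23 with the terminal stannane.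

Step 20
Reactants: 23 the enol silane vinyl iodide; 39 the tetraenyl stannane aldehyde
Product: 40 seco enol silane aldehyde (C1–O–C27 ester with the all-E C16–C25 pentaene, C9 silyl enol ether and C11 aldehyde)
Conditions: Pd2(dba)3 (5 mol%), AsPh3 (40 mol%), DMF/THF, rt, dark; Et3N-treated silica
Reagents that add atoms: none
Why: Stille coupling under neutral, base-free conditions should form the C23–C24 bond with retention and is the one union that tolerates the aldehyde and the silyl enol ether side by side.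

Step 21
Reactants: 40 seco enol silane aldehyde
Product: 42 macrocyclic β-hydroxy ketone (28-membered lactone with 9-oxo, 11-hydroxy and 3,5,13,15-tetrakis-silyloxy groups), via difluoroboron aldolate 41 (not isolated)
Conditions: BF3·OEt2 (3 equiv), CH2Cl2, −78 °C, slow addition of 40 to a final 0.5 mM; aq NaHCO3
Reagents that add atoms: none
Why: BF3 coordinates the C11 aldehyde and the terminal carbon C10 of the C9 silyl enol ether attacks it through an open transition state; the silyloxocarbenium ion formed loses its silyl group to fluoride, leaving a difluoroboron aldolate that gives the free β-hydroxy ketone on work-up. The closest known reaction type is the Lewis-acid-mediated Mukaiyama aldol addition of methyl-ketone enol silanes to β-silyloxy aldehydes, run here intramolecularly. The 28-membered ring closes in a 28-(enolendo)-exo-trig mode, the aldehyde oxygen ending outside the ring. The new C11 stereocentre is controlled by the silyloxy stereocentre C13 β to the aldehyde: in the dipole-minimised open transition state the nucleophile should approach the Si face, anti to the C13–C14 residue, giving the 11,13-anti carbinol required for the target. The step needs regiocontrol at the nucleophile, secured by the preformed terminal enol silane in a base-free medium, cyclisation over oligomerisation, secured by slow addition at high dilution, and facial selectivity, secured by the 1,3-anti bias of C13. Exposure of the pentaene and its allylic C15 silyl ether to the Lewis acid is limited by working at −78 °C.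

Step 22
Reactants: 42 macrocyclic β-hydroxy ketone
Product: 44 macrocyclic 9,11-syn diol (3,5,13,15-tetrakis-silyl ether), via diethylboron chelate 43 (not isolated)
Conditions: Et2BOMe, THF/MeOH (4:1), −78 °C; then NaBH4, −78 °C; MeOH co-evaporation
Reagents that add atoms: none
Why: In the Narasaka–Prasad reduction the boron chelate of the C11 hydroxyl and C9 carbonyl adopts a half-chair that takes external hydride axially, which should give the 9,11-syn diol and set C9 without reducing the lactone.

Step 23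
Reactants: 44 macrocyclic 9,11-syn diol
Product: 45 CNP0245606.1 (the target hexol)
Conditions: HF·pyridine, excess pyridine, THF, 0 °C to rt
Reagents that add atoms: none
Why: Buffered fluoride should cleave the four secondary silyl ethers without ionising the C15 allylic position or opening the lactone.

Compound list
1 | 1-methylcyclopentene | CC1=CCCC1 | starting material
2 | secondary ozonide of 1 (1-methyl-6,7,8-trioxabicyclo[3.2.1]octane) | CC12CCCC(OO1)O2 | intermediate (not isolated)
3 | 5-oxohexanal | CC(=O)CCCC=O | intermediate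
4 | allyltributylstannane | C=CC[Sn](CCCC)(CCCC)CCCC | starting material
5 | (S)-6-hydroxynon-8-en-2-one | CC(=O)CCC[C@H](O)CC=C | intermediate
6 | (S)-6-[(tert-butyldimethylsilyl)oxy]non-8-en-2-one | CC(=O)CCC[C@H](O[Si](C)(C)C(C)(C)C)CC=C | intermediate
7 | 1,2,4-trioxolane (ozonide) of 6 | CC(=O)CCC[C@H](O[Si](C)(C)C(C)(C)C)CC1OCOO1 | intermediate (not isolated)
8 | (S)-3-[(tert-butyldimethylsilyl)oxy]-7-oxooctanal | CC(=O)CCC[C@H](O[Si](C)(C)C(C)(C)C)CC=O | intermediate
9 | (S)-4-benzyl-3-propionyloxazolidin-2-one | CCC(=O)N1[C@@H](Cc2ccccc2)COC1=O | starting material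
10 | dibutylboron (Z)-enolate of 9 | C/C=C(\OB(CCCC)CCCC)N1[C@@H](Cc2ccccc2)COC1=O | intermediate (not isolated)
11 | (S)-4-benzyl-3-[(2S,3R,5S)-5-[(tert-butyldimethylsilyl)oxy]-3-hydroxy-2-methyl-9-oxodecanoyl]oxazolidin-2-one | CC(=O)CCC[C@H](O[Si](C)(C)C(C)(C)C)C[C@@H](O)[C@H](C)C(=O)N1[C@@H](Cc2ccccc2)COC1=O | intermediate
12 | (S)-4-benzyl-3-[(2S,3R,5S)-3,5-bis[(tert-butyldimethylsilyl)oxy]-2-methyl-9-oxodecanoyl]oxazolidin-2-one | CC(=O)CCC[C@H](O[Si](C)(C)C(C)(C)C)C[C@@H](O[Si](C)(C)C(C)(C)C)[C@H](C)C(=O)N1[C@@H](Cc2ccccc2)COC1=O | intermediate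
13 | lithium (2S,3R,5S)-3,5-bis[(tert-butyldimethylsilyl)oxy]-2-methyl-9-oxodecaneperoxoate | CC(=O)CCC[C@H](O[Si](C)(C)C(C)(C)C)C[C@@H](O[Si](C)(C)C(C)(C)C)[C@H](C)C(=O)OO[Li] | intermediate (not isolated)
14 | (2S,3R,5S)-3,5-bis[(tert-butyldimethylsilyl)oxy]-2-methyl-9-oxodecanoic acid | CC(=O)CCC[C@H](O[Si](C)(C)C(C)(C)C)C[C@@H](O[Si](C)(C)C(C)(C)C)[C@H](C)C(=O)O | intermediate
15 | (2R,3R)-2,3-dimethyloxirane | C[C@H]1O[C@@H]1C | starting material
16 | lithium acetylide–ethylenediamine complex | [Li]C#C.NCCN | starting material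
17 | (2R,3R)-3-methylpent-4-yn-2-ol | O[C@H](C)[C@H](C)C#C | intermediate
18 | (E)-alkenylzirconocene chloride of 17 with the hydroxyl as zirconocene chloride alkoxide | Cl[Zr](C1C=CC=C1)(C1C=CC=C1)O[C@H](C)[C@H](C)/C=C/[Zr](Cl)(C1C=CC=C1)C1C=CC=C1 | intermediate (not isolated)
19 | (2R,3R,4E)-5-iodo-3-methylpent-4-en-2-ol | O[C@H](C)[C@H](C)/C=C/I | intermediate
20 | mixed anhydride of 14 with 2,4,6-trichlorobenzoic acid | CC(=O)CCC[C@H](O[Si](C)(C)C(C)(C)C)C[C@@H](O[Si](C)(C)C(C)(C)C)[C@H](C)C(=O)OC(=O)c1c(Cl)cc(Cl)cc1Cl | intermediate (not isolated)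
21 | (2R,3R,4E)-5-iodo-3-methylpent-4-en-2-yl (2S,3R,5S)-3,5-bis[(tert-butyldimethylsilyl)oxy]-2-methyl-9-oxodecanoate | CC(=O)CCC[C@H](O[Si](C)(C)C(C)(C)C)C[C@@H](O[Si](C)(C)C(C)(C)C)[C@H](C)C(=O)O[C@H](C)[C@H](C)/C=C/I | intermediate
22 | lithium enolate of 21 (C9–OLi, C9=C10) | [Li]OC(=C)CCC[C@H](O[Si](C)(C)C(C)(C)C)C[C@@H](O[Si](C)(C)C(C)(C)C)[C@H](C)C(=O)O[C@H](C)[C@H](C)/C=C/I | intermediate (not isolated)
23 | (2R,3R,4E)-5-iodo-3-methylpent-4-en-2-yl (2S,3R,5S)-3,5,9-tris[(tert-butyldimethylsilyl)oxy]-2-methyldec-9-enoate | C=C(O[Si](C)(C)C(C)(C)C)CCC[C@H](O[Si](C)(C)C(C)(C)C)C[C@@H](O[Si](C)(C)C(C)(C)C)[C@H](C)C(=O)O[C@H](C)[C@H](C)/C=C/I | intermediate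
24 | glutaconaldehyde potassium salt (potassium (1E,3E)-5-oxopenta-1,3-dien-1-olate) | [K+].[O-]/C=C/C=C/C=O | starting material
25 | (2E,4E)-5-bromopenta-2,4-dienal | Br/C=C/C=C/C=O | intermediate
26 | (triphenylphosphoranylidene)acetaldehyde | O=CC=P(c1ccccc1)(c1ccccc1)c1ccccc1 | starting material
27 | (2E,4E,6E)-7-bromohepta-2,4,6-trienal | Br/C=C/C=C/C=C/C=O | intermediate
28 | (S)-4-benzyl-3-propionylthiazolidine-2-thione | CCC(=O)N1[C@@H](Cc2ccccc2)CSC1=S | starting material
29 | trichlorotitanium (Z)-enolate of 28 | C/C=C(\O[Ti](Cl)(Cl)Cl)N1[C@@H](Cc2ccccc2)CSC1=S | intermediate (not isolated)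
30 | (S)-4-benzyl-3-[(2S,3R,4E,6E,8E)-9-bromo-3-hydroxy-2-methylnona-4,6,8-trienoyl]thiazolidine-2-thione | Br/C=C/C=C/C=C/[C@@H](O)[C@H](C)C(=O)N1[C@@H](Cc2ccccc2)CSC1=S | intermediate
31 | ethyl potassium malonate | [K+].[O-]C(=O)CC(=O)OCC | starting material
32 | acylmalonic half-ester (2-carboxy derivative of 33) | Br/C=C/C=C/C=C/[C@@H](O)[C@H](C)C(=O)C(C(=O)O)C(=O)OCC | intermediate (not isolated)
33 | ethyl (4S,5R,6E,8E,10E)-11-bromo-5-hydroxy-4-methyl-3-oxoundeca-6,8,10-trienoate | Br/C=C/C=C/C=C/[C@@H](O)[C@H](C)C(=O)CC(=O)OCC | intermediate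
34 | ethyl (3R,4R,5R,6E,8E,10E)-11-bromo-3,5-dihydroxy-4-methylundeca-6,8,10-trienoate | Br/C=C/C=C/C=C/[C@@H](O)[C@H](C)[C@H](O)CC(=O)OCC | intermediate
35 | ethyl (3R,4R,5R,6E,8E,10E)-11-bromo-3,5-bis[(tert-butyldimethylsilyl)oxy]-4-methylundeca-6,8,10-trienoate | Br/C=C/C=C/C=C/[C@@H](O[Si](C)(C)C(C)(C)C)[C@H](C)[C@H](O[Si](C)(C)C(C)(C)C)CC(=O)OCC | intermediate
36 | diisobutylaluminium hemiacetal of 35 | Br/C=C/C=C/C=C/[C@@H](O[Si](C)(C)C(C)(C)C)[C@H](C)[C@H](O[Si](C)(C)C(C)(C)C)CC(OCC)O[Al](CC(C)C)CC(C)C | intermediate (not isolated)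
37 | (3R,4R,5R,6E,8E,10E)-11-bromo-3,5-bis[(tert-butyldimethylsilyl)oxy]-4-methylundeca-6,8,10-trienal | Br/C=C/C=C/C=C/[C@@H](O[Si](C)(C)C(C)(C)C)[C@H](C)[C@H](O[Si](C)(C)C(C)(C)C)CC=O | intermediate
38 | (E)-1,2-bis(tributylstannyl)ethene | CCCC[Sn](CCCC)(CCCC)/C=C/[Sn](CCCC)(CCCC)CCCC | starting material
39 | (3R,4R,5R,6E,8E,10E,12E)-3,5-bis[(tert-butyldimethylsilyl)oxy]-4-methyl-13-(tributylstannyl)trideca-6,8,10,12-tetraenal | CCCC[Sn](CCCC)(CCCC)/C=C/C=C/C=C/C=C/[C@@H](O[Si](C)(C)C(C)(C)C)[C@H](C)[C@H](O[Si](C)(C)C(C)(C)C)CC=O | intermediate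
40 | seco enol silane aldehyde: (2R,3R,4E,6E,8E,10E,12E,14R,15R,16R)-14,16-bis[(tert-butyldimethylsilyl)oxy]-3,15-dimethyl-18-oxooctadeca-4,6,8,10,12-pentaen-2-yl (2S,3R,5S)-3,5,9-tris[(tert-butyldimethylsilyl)oxy]-2-methyldec-9-enoate | C=C(O[Si](C)(C)C(C)(C)C)CCC[C@H](O[Si](C)(C)C(C)(C)C)C[C@@H](O[Si](C)(C)C(C)(C)C)[C@H](C)C(=O)O[C@H](C)[C@H](C)/C=C/C=C/C=C/C=C/C=C/[C@@H](O[Si](C)(C)C(C)(C)C)[C@H](C)[C@H](O[Si](C)(C)C(C)(C)C)CC=O | intermediate
41 | difluoroboron aldolate of 42 (C11–O–BF2) | O=C1CCC[C@H](O[Si](C)(C)C(C)(C)C)C[C@@H](O[Si](C)(C)C(C)(C)C)[C@H](C)C(=O)O[C@H](C)[C@H](C)/C=C/C=C/C=C/C=C/C=C/[C@@H](O[Si](C)(C)C(C)(C)C)[C@H](C)[C@H](O[Si](C)(C)C(C)(C)C)C[C@@H](OB(F)F)C1 | intermediate (not isolated)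
42 | macrocyclic β-hydroxy ketone: 28-membered lactone with 9-oxo, 11-hydroxy and 3,5,13,15-tetrakis[(tert-butyldimethylsilyl)oxy] groups, all stereocentres as in the target | O=C1CCC[C@H](O[Si](C)(C)C(C)(C)C)C[C@@H](O[Si](C)(C)C(C)(C)C)[C@H](C)C(=O)O[C@H](C)[C@H](C)/C=C/C=C/C=C/C=C/C=C/[C@@H](O[Si](C)(C)C(C)(C)C)[C@H](C)[C@H](O[Si](C)(C)C(C)(C)C)C[C@@H](O)C1 | intermediate
43 | diethylboron chelate of 42 (C11–O–BEt2 bound to the C9 carbonyl) | O=C1CCC[C@H](O[Si](C)(C)C(C)(C)C)C[C@@H](O[Si](C)(C)C(C)(C)C)[C@H](C)C(=O)O[C@H](C)[C@H](C)/C=C/C=C/C=C/C=C/C=C/[C@@H](O[Si](C)(C)C(C)(C)C)[C@H](C)[C@H](O[Si](C)(C)C(C)(C)C)C[C@@H](OB(CC)CC)C1 | intermediate (not isolated)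
44 | macrocyclic 9,11-syn diol: 3,5,13,15-tetrakis(tert-butyldimethylsilyl) ether of the target | O[C@H]1CCC[C@H](O[Si](C)(C)C(C)(C)C)C[C@@H](O[Si](C)(C)C(C)(C)C)[C@H](C)C(=O)O[C@H](C)[C@H](C)/C=C/C=C/C=C/C=C/C=C/[C@@H](O[Si](C)(C)C(C)(C)C)[C@H](C)[C@H](O[Si](C)(C)C(C)(C)C)C[C@@H](O)C1 | intermediate
45 | CNP0245606.1: (3S,4R,6S,10S,12S,14R,15R,16R,17E,19E,21E,23E,25E,27R,28R)-4,6,10,12,14,16-hexahydroxy-3,15,27,28-tetramethyl-1-oxacyclooctacosa-17,19,21,23,25-pentaen-2-one | C[C@H]1[C@H](O)/C=C/C=C/C=C/C=C/C=C/[C@@H](C)[C@@H](C)OC(=O)[C@@H](C)[C@H](O)C[C@@H](O)CCC[C@H](O)C[C@H](O)C[C@H]1O | target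

Total step count: 23. Longest linear sequence: 13 steps (steps 1–7, 10, 11, 20–23, from 1-methylcyclopentene).

Steps most likely to fail

Step 21. The facial bias at C11 may be too weak, because a silyl-protected C13 oxygen gives a smaller 1,3-anti preference than an alkoxy group and the macrocyclic tether may oppose it. The Lewis acid may also strip the enol silane or ionise the C15 silyloxy group next to the pentaene before the ring closes. The fallback keeps the same C10–C11 ring closure but runs it reductively under neutral conditions. It sets out from 23: N-chlorosuccinimide in THF at −78 °C should convert the enol silane into the chloromethyl ketone F1. Stille coupling of the chloromethyl ketone F1 with stannane 39 (Pd2(dba)3, AsPh3, DMF, rt) should give the seco chloro ketone aldehyde F2. SmI2 in THF at −78 °C under high dilution should then effect a Reformatsky-type aldol ring closure of the seco chloro ketone aldehyde F2 through a closed, metal-bridged transition state. The route is rejoined at 42.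

Step 20. The long tetraenyl stannane may undergo protodestannylation or homocoupling faster than cross-coupling, with further loss on purification of the acid-sensitive product. The fallback moves the tin to the other partner so that no tetraenyl stannane is needed. It sets out from 23 and 37: Stille coupling of 23 with an excess of 38 should give the dienyl stannane F3. The dienyl stannane F3 is then coupled with the bromotrienyl aldehyde 37 under the same palladium catalysis. The route is rejoined at 40.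

Step 11. Deprotonation may compete at the ester α-carbon C2, leading to epimerisation or β-elimination of the C3 silyloxy group. The fallback forms the enol silane before the ester, where the carboxylate shields C2. It sets out from 14: LiN(SiMe3)2 (2.2 equiv) and TBSCl should give the silyl ester enol silane F4. K2CO3 in MeOH/H2O at 0 °C should cleave only the silyl ester to give the enol silane acid F5. Yamaguchi activation of the enol silane acid F5 should give the mixed anhydride F6, and the mixed anhydride F6 is then esterified with 19 under DMAP catalysis. The route is rejoined at 23.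

Further compounds
F1 | step 21 | (2R,3R,4E)-5-iodo-3-methylpent-4-en-2-yl (2S,3R,5S)-3,5-bis[(tert-butyldimethylsilyl)oxy]-10-chloro-2-methyl-9-oxodecanoate | ClCC(=O)CCC[C@H](O[Si](C)(C)C(C)(C)C)C[C@@H](O[Si](C)(C)C(C)(C)C)[C@H](C)C(=O)O[C@H](C)[C@H](C)/C=C/I
F2 | step 21 | seco chloro ketone aldehyde (40 with the enol silane replaced by a C9 ketone bearing C10–Cl) | ClCC(=O)CCC[C@H](O[Si](C)(C)C(C)(C)C)C[C@@H](O[Si](C)(C)C(C)(C)C)[C@H](C)C(=O)O[C@H](C)[C@H](C)/C=C/C=C/C=C/C=C/C=C/[C@@H](O[Si](C)(C)C(C)(C)C)[C@H](C)[C@H](O[Si](C)(C)C(C)(C)C)CC=O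
F3 | step 20 | (2R,3R,4E,6E)-3-methyl-7-(tributylstannyl)hepta-4,6-dien-2-yl (2S,3R,5S)-3,5,9-tris[(tert-butyldimethylsilyl)oxy]-2-methyldec-9-enoate | C=C(O[Si](C)(C)C(C)(C)C)CCC[C@H](O[Si](C)(C)C(C)(C)C)C[C@@H](O[Si](C)(C)C(C)(C)C)[C@H](C)C(=O)O[C@H](C)[C@H](C)/C=C/C=C/[Sn](CCCC)(CCCC)CCCC
F4 | step 11 | tert-butyldimethylsilyl (2S,3R,5S)-3,5,9-tris[(tert-butyldimethylsilyl)oxy]-2-methyldec-9-enoate | C=C(O[Si](C)(C)C(C)(C)C)CCC[C@H](O[Si](C)(C)C(C)(C)C)C[C@@H](O[Si](C)(C)C(C)(C)C)[C@H](C)C(=O)O[Si](C)(C)C(C)(C)C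
F5 | step 11 | (2S,3R,5S)-3,5,9-tris[(tert-butyldimethylsilyl)oxy]-2-methyldec-9-enoic acid | C=C(O[Si](C)(C)C(C)(C)C)CCC[C@H](O[Si](C)(C)C(C)(C)C)C[C@@H](O[Si](C)(C)C(C)(C)C)[C@H](C)C(=O)O
F6 | step 11 | mixed anhydride of F5 with 2,4,6-trichlorobenzoic acid | C=C(O[Si](C)(C)C(C)(C)C)CCC[C@H](O[Si](C)(C)C(C)(C)C)C[C@@H](O[Si](C)(C)C(C)(C)C)[C@H](C)C(=O)OC(=O)c1c(Cl)cc(Cl)cc1Cl
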